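**Strategy.** The cyclohexane ring of colupone (C1 enol carbon, C2 carrying the isobutyryl group, C3 and C5 carbonyls, C4 and C6 each with two prenyl groups) hides a head-to-tail dimer of diprenylketene in C3–C4–C5–C6. The route therefore builds 2,2,4,4-tetraprenylcyclobutane-1,3-dione and enlarges this four-membered ring by two atoms in one operation. The carbanion of methyl isobutyrylacetate opens one strained C(=O)–C(prenyl)2 bond by retro-Claisen acyl transfer, and the liberated ketone enolate closes onto the ester (Dieckmann), inserting C2–C1 and delivering the complete acyltrione. The precursor is the symmetric, non-enolisable ketene dimer, so no regiochemical question arises.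

Key step: step 5

Remark: colupone has no stereocentre and no stereogenic double bond, so it is achiral and needs no stereocontrol; it is drawn as the enol tautomer of the target SMILES.

Step 1
Reactants: 1 dimethyl malonate; 2 prenyl bromide (1-bromo-3-methylbut-2-ene, 2.2 equiv)
Product: 3 dimethyl 2,2-bis(3-methylbut-2-en-1-yl)malonate
Conditions: NaH (2.2 equiv), THF/DMF, 0 °C → 50 °C
Reagents that add atoms: none
Why: Double malonic ester alkylation, in which the malonate anion displaces bromide twice by SN2 at the unhindered primary allylic carbon, should give the gem-diprenyl diester without SN2′ transposition; no stereocentre is formed.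

Step 2
Reactants: 3 dimethyl 2,2-bis(3-methylbut-2-en-1-yl)malonate
Product: 5 5-methyl-2-(3-methylbut-2-en-1-yl)hex-4-enoic acid, via 2,2-diprenylmalonic acid 4 (not isolated)
Conditions: KOH, MeOH/H2O, reflux; cold 1 M HCl to pH 2, extract; then Cu2O (cat.), MeCN, reflux
Reagents that add atoms: potassium hydroxide, [K+].[OH-]
Why: Saponification and decarboxylation (malonic ester synthesis), with the copper(I)-catalysed decarboxylation keeping temperature and acidity low enough that the carboxyl group should not add to the prenyl double bonds; the α-carbon carries two identical prenyl groups and is not a stereocentre.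

Step 3
Reactants: 5 5-methyl-2-(3-methylbut-2-en-1-yl)hex-4-enoic acid
Product: 6 5-methyl-2-(3-methylbut-2-en-1-yl)hex-4-enoyl chloride
Conditions: Ghosez's reagent (1.1 equiv), CH2Cl2, 0 °C → rt; concentrate, use crude
Reagents that add atoms: Ghosez's reagent (1-chloro-N,N,2-trimethylprop-1-en-1-amine), CC(C)=C(Cl)N(C)C
Why: Acyl chloride formation with an α-chloroenamine under neutral conditions releases no free HCl, so the trisubstituted alkenes should escape hydrochlorination.

Step 4
Reactants: 6 5-methyl-2-(3-methylbut-2-en-1-yl)hex-4-enoyl chloride (two molecules)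
Product: 8 2,2,4,4-tetrakis(3-methylbut-2-en-1-yl)cyclobutane-1,3-dione, via diprenylketene 7 (not isolated)
Conditions: Et3N (1.5 equiv), toluene, reflux, 24–48 h; filter
Reagents that add atoms: none
Why: Amine-mediated dehydrochlorination of the α-branched acyl chloride to the ketoketene and its thermal head-to-tail [2+2] cyclodimerisation is the established way to 2,2,4,4-tetraalkylcyclobutane-1,3-diones, the ketene polarity fixing the alternating C(prenyl)2/C=O pattern; no stereocentre results.

Step 5
Reactants: 8 2,2,4,4-tetrakis(3-methylbut-2-en-1-yl)cyclobutane-1,3-dione; 9 methyl 4-methyl-3-oxopentanoate (methyl isobutyrylacetate, 1.1 equiv)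
Product: 11 colupone, via ring-opened tricarbonyl ester 10 (not isolated)
Conditions: 9, NaH (1.1 equiv), THF, 0 °C; add 8, THF/DMF, 70 °C; then t-BuOK (1.5 equiv), 0 → 50 °C; cold 1 M HCl work-up
Reagents that add atoms: none
Why: Proposed new method: the sodium enolate of 9 adds through carbon to one of the two equivalent, strain-activated carbonyl groups of 8, and the tetrahedral alkoxide collapses with cleavage of the adjacent C(=O)–C(prenyl)2 ring bond (retro-Claisen, driven by release of cyclobutane strain), giving after proton transfer the tricarbonyl methanide of 10 with a free CH(prenyl)2 ketone terminus. t-BuOK then forms the enolate of this ketone, which attacks the methyl ester in a 6-exo-trig Dieckmann (Claisen) closure and expels methoxide, so that the C2(isobutyryl)–C1(=O) unit of 9 is inserted into one ring bond of 8 and the four-membered ring becomes the six-membered ring with its four carbons retained as C3, C4, C5 and C6. The closest known reaction types are the alkoxide-induced retro-Claisen opening of 2,2,4,4-tetraalkylcyclobutane-1,3-diones to β-keto esters, the base-induced conversion of dimethylketene dimer into hexamethylcyclohexane-1,3,5-trione and Dieckmann closures to syncarpic-acid-type triones; the use of a β-keto ester carbanion as the ring-opening nucleophile is the untested element. No stereocentre is formed, since the product is achiral. The step needs C- rather than O-acylation in both C–C bond formations and Claisen rather than aldol closure onto the isobutyryl ketone; the enol ester, enol lactone and aldolate alternatives are reversible under aprotic base, whereas the chelated anion of the 2-acyl-1,3,5-trione is the thermodynamic sink. The symmetry of 8 removes any choice of carbonyl or ring bond, and alkoxide is kept out of the flask until 8 is consumed so that it cannot open 8 to a simple β-keto ester.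

**Compound list**

1 | dimethyl malonate | COC(=O)CC(=O)OC | starting material
2 | prenyl bromide (1-bromo-3-methylbut-2-ene) | CC(C)=CCBr | starting material
3 | dimethyl 2,2-bis(3-methylbut-2-en-1-yl)malonate | COC(=O)C(CC=C(C)C)(CC=C(C)C)C(=O)OC | intermediate
4 | 2,2-bis(3-methylbut-2-en-1-yl)malonic acid | OC(=O)C(CC=C(C)C)(CC=C(C)C)C(=O)O | intermediate (not isolated)
5 | 5-methyl-2-(3-methylbut-2-en-1-yl)hex-4-enoic acid | CC(C)=CCC(CC=C(C)C)C(=O)O | intermediate
6 | 5-methyl-2-(3-methylbut-2-en-1-yl)hex-4-enoyl chloride | CC(C)=CCC(CC=C(C)C)C(Cl)=O | intermediate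
7 | diprenylketene (5-methyl-2-(3-methylbut-2-en-1-yl)hexa-1,4-dien-1-one) | CC(C)=CCC(CC=C(C)C)=C=O | intermediate (not isolated)
8 | 2,2,4,4-tetrakis(3-methylbut-2-en-1-yl)cyclobutane-1,3-dione | CC(C)=CCC1(CC=C(C)C)C(=O)C(CC=C(C)C)(CC=C(C)C)C1=O | intermediate
9 | methyl 4-methyl-3-oxopentanoate | COC(=O)CC(=O)C(C)C | starting material
10 | methyl 9-methyl-2-(2-methylpropanoyl)-4,4,6-tris(3-methylbut-2-en-1-yl)-3,5-dioxodec-8-enoate (formed as its sodium salt) | COC(=O)C(C(=O)C(C)C)C(=O)C(CC=C(C)C)(CC=C(C)C)C(=O)C(CC=C(C)C)CC=C(C)C | intermediate (not isolated)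
11 | colupone | CC(C)=CCC1(CC=C(C)C)C(=O)C(C(=O)C(C)C)=C(O)C(CC=C(C)C)(CC=C(C)C)C1=O | target

**Total step count:** 5. **Longest linear sequence:** 5 steps (1 → 3 → 5 → 6 → 8 → 11).

**Steps most likely to fail**

1. Step 5 (Proposed new method). The bulky, stabilised carbanion may add too slowly to a carbonyl flanked by two quaternary carbons, or the closure may divert to O-acylation or aldol addition. The fallback uses known chemistry, sets out from 8 and returns at 11 by two successive one-carbon ring expansions.
   - Diazomethane (Et2O/MeOH, 0 °C) should homologate the strained ketone of 8 by addition and 1,2-shift of a ring carbon, giving 2,2,4,4-tetrakis(3-methylbut-2-en-1-yl)cyclopentane-1,3-dione F1.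
   - The only enolisable CH2 of F1 is hydroxylated through its potassium enolate (KHMDS, THF, −78 °C; 2-(phenylsulfonyl)-3-phenyloxaziridine) to racemic 5-hydroxy-2,2,4,4-tetrakis(3-methylbut-2-en-1-yl)cyclopentane-1,3-dione F2.
   - Dess–Martin oxidation then gives 3,3,5,5-tetrakis(3-methylbut-2-en-1-yl)cyclopentane-1,2,4-trione F3.
   - Separately, isobutyryl chloride (CC(C)C(Cl)=O) and excess diazomethane give 1-diazo-3-methylbutan-2-one F4.
   - F3 and F4 with BF3·OEt2 (CH2Cl2, −78 → 0 °C) should react by addition of the diazo carbon to one of the two equivalent vicinal carbonyls and 1,2-acyl shift with loss of nitrogen (Eistert-type ring expansion of a 1,2-dione). This inserts the isobutyryl-bearing carbon between the two carbonyls and gives 11.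

2. Step 4. Dimerisation of the hindered ketoketene may be sluggish, so that oligomerisation or addition of the ketene to unreacted acyl chloride takes over. The fallback sets out from 6 and returns at 8.
   - The ketene 7 is generated from 6 with Et3N as before, but in the presence of ethoxyacetylene (CCOC#C), a far better ketenophile than the ketene itself. The [2+2] cycloaddition should give 3-ethoxy-4,4-bis(3-methylbut-2-en-1-yl)cyclobut-2-en-1-one F5.
   - Cold dilute HCl in THF hydrolyses the vinylogous ester to 2,2-bis(3-methylbut-2-en-1-yl)cyclobutane-1,3-dione F6, which exists largely as its enol.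
   - Tsuji–Trost allylation of F6 with methyl prenyl carbonate (COC(=O)OCC=C(C)C, 2.2 equiv; Pd(PPh3)4 cat., THF) should place two prenyl groups on the remaining CH2. Attack occurs at the unsubstituted allyl terminus and O-allylated material re-ionises, giving 8.

3. Step 2. During acidification and decarboxylation the carboxyl group may add to a prenyl double bond (lactonisation), or the alkenes may be hydrated. The fallback sets out from 3 and returns at 5.
   - Krapcho dealkoxycarbonylation of 3 (LiCl, wet DMSO, 150 °C) under neutral conditions should give methyl 5-methyl-2-(3-methylbut-2-en-1-yl)hex-4-enoate F7.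
   - Saponification with LiOH (THF/H2O, rt) and acidification to pH 4 gives 5.

**Further compounds**

F1 | step 5 | 2,2,4,4-tetrakis(3-methylbut-2-en-1-yl)cyclopentane-1,3-dione | CC(C)=CCC1(CC=C(C)C)C(=O)CC(CC=C(C)C)(CC=C(C)C)C1=O
F2 | step 5 | 5-hydroxy-2,2,4,4-tetrakis(3-methylbut-2-en-1-yl)cyclopentane-1,3-dione (racemic) | CC(C)=CCC1(CC=C(C)C)C(=O)C(O)C(CC=C(C)C)(CC=C(C)C)C1=O
F3 | step 5 | 3,3,5,5-tetrakis(3-methylbut-2-en-1-yl)cyclopentane-1,2,4-trione | CC(C)=CCC1(CC=C(C)C)C(=O)C(=O)C(CC=C(C)C)(CC=C(C)C)C1=O
F4 | step 5 | 1-diazo-3-methylbutan-2-one | CC(C)C(=O)C=[N+]=[N-]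
F5 | step 4 | 3-ethoxy-4,4-bis(3-methylbut-2-en-1-yl)cyclobut-2-en-1-one | CCOC1=CC(=O)C1(CC=C(C)C)CC=C(C)C
F6 | step 4 | 2,2-bis(3-methylbut-2-en-1-yl)cyclobutane-1,3-dione | CC(C)=CCC1(CC=C(C)C)C(=O)CC1=O
F7 | step 2 | methyl 5-methyl-2-(3-methylbut-2-en-1-yl)hex-4-enoate | COC(=O)C(CC=C(C)C)CC=C(C)C
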